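**Strategy.** The oxolane ring (O1, C2 aryl, C3 CH2OH arm, C4 aroyl, C5H2) is unfolded to a butanolide in which C5 is the lactone carbonyl, C4 the α-carbon, C3 the β-carbon and C2 the stereocentre of a cheap chiral butenolide. The key step exploits the adjacent, trans-disposed ring carbons C3 and C4, each carrying a one-carbon branch. One copper-catalysed operation adds a silylmethyl Grignard reagent (latent CH2OH) to C3 of the O-trityl butenolide and traps the enolate at C4 with O-benzylsyringaldehyde; C2 directs C3, and C3 directs C4. C2 is finally sacrificed: its side chain becomes CO2H, and nickel/photoredox decarboxylative arylation installs the aryl group trans to C3.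

Key step: step 4

Remark on labels: O1 and C2–C5 in the text follow the target numbering above; "lactone C3/C4/C5" refers to the butanolide; systematic names carry their own locants.

Remark on the carbinol (assumption): the carbinol carbon made in step 4 is taken to form as a mixture of epimers. Compounds 8–14 are carried as that mixture, which is merged by oxidation in step 9. C4 is then already trans to C3, so no separate epimerisation step is planned.

Remark on protecting groups: the alcohol freed by the Tamao oxidation is 1,4-related to the primary alcohol that arises from the lactone carbonyl. Left free, the two would close a 3,4-disubstituted oxolane, so it is capped (step 6) before the lactone is reduced. Trityl on the butenolide oxygen and TBDPS on the C3 arm are chosen so that the two primary oxygens are released by different reagents (acid, then fluoride). The aryl bromide is used as its benzyl ether, because a free phenol would be deprotonated under the coupling conditions.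

Step 1
Reactants: 1 (S)-5-(hydroxymethyl)furan-2(5H)-one
Product: 2 (S)-5-[(trityloxy)methyl]furan-2(5H)-one
Conditions: TrCl, pyridine, DMAP (cat.), CH2Cl2, rt
Reagents that add atoms: trityl chloride, ClC(c1ccccc1)(c1ccccc1)c1ccccc1
Why: Tritylation of the primary alcohol (etherification through the trityl cation) under weakly basic conditions leaves the base-sensitive γ-stereocentre untouched, and the bulky ether later shields one ring face and can be removed by acid beside a silyl ether.

Step 2
Reactants: 3 syringaldehyde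
Product: 4 4-(benzyloxy)-3,5-dimethoxybenzaldehyde
Conditions: BnBr, K2CO3, DMF, 60 °C
Reagents that add atoms: benzyl bromide, BrCc1ccccc1
Why: Williamson etherification of the phenoxide masks the acidic phenol, which would otherwise quench the Grignard reagent and the enolate in step 4.

Step 3
Reactants: 5 (chloromethyl)(isopropoxy)dimethylsilane
Product: 6 [(isopropoxydimethylsilyl)methyl]magnesium chloride (used as a THF solution)
Conditions: Mg turnings, BrCH2CH2Br (cat.), THF, reflux
Reagents that add atoms: magnesium, [Mg]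
Why: Grignard formation by insertion of magnesium into the activated α-silyl C–Cl bond, the hindered isopropoxy group on silicon resisting attack by the reagent.

Step 4
Reactants: 2 (S)-5-[(trityloxy)methyl]furan-2(5H)-one; 6 [(isopropoxydimethylsilyl)methyl]magnesium chloride; 4 4-(benzyloxy)-3,5-dimethoxybenzaldehyde
Product: 9 (3R,4S,5S)-3-{[4-(benzyloxy)-3,5-dimethoxyphenyl](hydroxy)methyl}-4-{[dimethyl(propan-2-yloxy)silyl]methyl}-5-[(trityloxy)methyl]oxolan-2-one (carbinol epimers), via chloromagnesium enolate 7 (not isolated), via chloromagnesium aldolate 8 (not isolated)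
Conditions: CuBr·SMe2 (20 mol%), 6 (1.3 equiv), THF, −78 °C; then 4 (1.5 equiv), −78 °C; aq. NH4Cl
Reagents that add atoms: none
Why: Transmetalation of 6 to monovalent copper gives a silylmethylcuprate that adds to the β-carbon of 2 (lactone C4, the future C3) through a π-complex and a trivalent copper σ-adduct, and reductive elimination leaves magnesium enolate 7, which adds to aldehyde 4 through a closed six-membered transition state to give aldolate 8, protonated on work-up. The closest known reaction type is the copper-mediated conjugate addition of Grignard reagents to 5-(alkoxymethyl)butenolides with aldehyde trapping of the enolate, a tandem Michael–aldol sequence. No ring is closed; the lactone ring is carried through unchanged. The lactone C4 centre is controlled by the C5 trityloxymethyl group, which shields one face so that the nucleophile enters anti to it, and the lactone C3 centre is controlled by the new C4 substituent, the aldehyde approaching the enolate trans to it. The step needs 1,4- over 1,2-addition, which copper catalysis at −78 °C should secure, and facial control, which the bulk of the trityl ether next to the stereocentre should secure. The carbinol carbon is formed without control, which is acceptable because it becomes a ketone in step 9.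

Step 5
Reactants: 9 the silylmethyl aldol lactone
Product: 10 (3R,4R,5S)-3-{[4-(benzyloxy)-3,5-dimethoxyphenyl](hydroxy)methyl}-4-(hydroxymethyl)-5-[(trityloxy)methyl]oxolan-2-one (carbinol epimers)
Conditions: 30% H2O2, KF, KHCO3, THF/MeOH (1:1), rt
Reagents that add atoms: hydrogen peroxide, OO
Why: Tamao oxidation (fluoride-assisted silicate formation, hydroperoxide attack and migration of the CH2 group from silicon to oxygen) converts the C–Si bond into C–OH under conditions that spare the lactone and the trityl and benzyl ethers, and any material in which the carbinol oxygen has displaced isopropoxide on silicon is oxidised to the same diol.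

Step 6
Reactants: 10 the diol lactone
Product: 11 (3R,4R,5S)-3-{[4-(benzyloxy)-3,5-dimethoxyphenyl](hydroxy)methyl}-4-{[(tert-butyldiphenylsilyl)oxy]methyl}-5-[(trityloxy)methyl]oxolan-2-one (carbinol epimers)
Conditions: TBDPSCl (1.1 equiv), imidazole, DMF, 0 °C
Reagents that add atoms: tert-butyl(chloro)diphenylsilane, CC(C)(C)[Si](Cl)(c1ccccc1)c1ccccc1
Why: Silylation with the bulky chloride is selective for the primary hydroxyl over the hindered secondary benzylic one, and it removes the only hydroxyl that could close an unwanted 3,4-disubstituted oxolane in step 8.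

Step 7
Reactants: 11 the silyl ether lactone
Product: 12 (2S,3R,4S)-1-[4-(benzyloxy)-3,5-dimethoxyphenyl]-3-{[(tert-butyldiphenylsilyl)oxy]methyl}-2-(hydroxymethyl)-5-(trityloxy)pentane-1,4-diol (C1 epimers)
Conditions: LiAlH4, THF, 0 °C; then Na2SO4·10H2O
Reagents that add atoms: none
Why: Hydride reduction of the lactone to the 1,4-diol breaks no C–O bond at a stereocentre, and the trityl, silyl and benzyl ethers are inert to LiAlH4 at 0 °C.

Step 8
Reactants: 12 the triol
Product: 14 [4-(benzyloxy)-3,5-dimethoxyphenyl]{(3S,4R,5S)-4-{[(tert-butyldiphenylsilyl)oxy]methyl}-5-[(trityloxy)methyl]oxolan-3-yl}methanol (carbinol epimers), via primary tosylate 13 (not isolated)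
Conditions: TsCl (1.1 equiv), Et3N, DMAP (cat.), CH2Cl2, 0 °C to 40 °C
Reagents that add atoms: none
Why: Sulfonylation should occur at the only primary hydroxyl, and the secondary hydroxyl next to the trityloxymethyl group then displaces the tosylate in a 5-exo-tet intramolecular Williamson etherification that keeps the configuration of the oxygen-bearing carbon, whereas closure by the benzylic hydroxyl would need a four-membered ring.

Step 9
Reactants: 14 the oxolane carbinol
Product: 15 [4-(benzyloxy)-3,5-dimethoxyphenyl]{(3S,4R,5S)-4-{[(tert-butyldiphenylsilyl)oxy]methyl}-5-[(trityloxy)methyl]oxolan-3-yl}methanone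
Conditions: Dess–Martin periodinane, NaHCO3, CH2Cl2, rt
Reagents that add atoms: none
Why: Dess–Martin oxidation of the secondary benzylic alcohol gives the aryl ketone and merges the carbinol epimers into one compound, while C4 next to the new carbonyl already has the more stable trans relation to C3 and so cannot be eroded by enolisation.

Step 10
Reactants: 15 the trityl ether ketone
Product: 16 [4-(benzyloxy)-3,5-dimethoxyphenyl]{(3S,4R,5S)-4-{[(tert-butyldiphenylsilyl)oxy]methyl}-5-(hydroxymethyl)oxolan-3-yl}methanone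
Conditions: AcOH/THF/H2O (3:1:1), 45 °C
Reagents that add atoms: none
Why: Acid-catalysed solvolysis of the trityl ether through the stabilised trityl cation leaves the primary TBDPS ether, the benzyl ether and the ketone intact, and no ionisable benzylic alcohol remains at this stage.

Step 11
Reactants: 16 the primary alcohol
Product: 18 (2S,3R,4S)-4-[4-(benzyloxy)-3,5-dimethoxybenzoyl]-3-{[(tert-butyldiphenylsilyl)oxy]methyl}oxolane-2-carboxylic acid, via aldehyde 17 (not isolated)
Conditions: TEMPO (20 mol%), PhI(OAc)2 (2.5 equiv), MeCN/H2O (1:1), rt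
Reagents that add atoms: water, O
Why: Oxoammonium oxidation (TEMPO with PhI(OAc)2 as terminal oxidant) takes the primary alcohol to aldehyde 17, whose hydrate is oxidised on to the acid, and any epimerisation at C2 is harmless because this centre is erased in step 13.

Step 12
Reactants: 19 4-bromo-2,6-dimethoxyphenol
Product: 20 2-(benzyloxy)-5-bromo-1,3-dimethoxybenzene
Conditions: BnBr, K2CO3, DMF, 60 °C
Reagents that add atoms: benzyl bromide, BrCc1ccccc1
Why: Williamson etherification masks the phenol, which would otherwise be deprotonated by Cs2CO3 and deactivate the aryl bromide toward oxidative addition in step 13.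

Step 13
Reactants: 18 the oxolane-2-carboxylic acid; 20 2-(benzyloxy)-5-bromo-1,3-dimethoxybenzene
Product: 22 [4-(benzyloxy)-3,5-dimethoxyphenyl]{(3S,4R,5S)-5-[4-(benzyloxy)-3,5-dimethoxyphenyl]-4-{[(tert-butyldiphenylsilyl)oxy]methyl}oxolan-3-yl}methanone, via cesium carboxylate 21 (not isolated)
Conditions: Ir[dF(CF3)ppy]2(dtbbpy)PF6 (2 mol%), NiCl2·glyme (10 mol%), 4,4'-di-tert-butyl-2,2'-bipyridine (15 mol%), Cs2CO3, 20 (2 equiv), DMF, blue LEDs, rt
Reagents that add atoms: none
Why: In this metallaphotoredox decarboxylative arylation the photoexcited iridium complex oxidises carboxylate 21, loss of CO2 gives the O1-stabilised C2 radical, the radical is captured by the aryl nickel bromide formed by oxidative addition of 20 to zerovalent nickel, and reductive elimination from trivalent nickel should form the C2–aryl bond on the face anti to the bulky silyloxymethyl group at C3, which resets C2 as the 2,3-trans isomer.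

Step 14
Reactants: 22 the silyl ether
Product: 23 [4-(benzyloxy)-3,5-dimethoxyphenyl]{(3S,4R,5S)-5-[4-(benzyloxy)-3,5-dimethoxyphenyl]-4-(hydroxymethyl)oxolan-3-yl}methanone
Conditions: TBAF, AcOH (1:1), THF, rt
Reagents that add atoms: none
Why: Fluoride-mediated desilylation driven by the strong Si–F bond frees the C3 hydroxymethyl group, and buffering with acetic acid keeps the β-alkoxy ketone and its α-centre away from basic conditions.

Step 15
Reactants: 23 the bis(benzyl ether)
Product: 24 (4-hydroxy-3,5-dimethoxyphenyl)[(3S,4R,5S)-5-(4-hydroxy-3,5-dimethoxyphenyl)-4-(hydroxymethyl)oxolan-3-yl]methanone (CID53356211)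
Conditions: H2 (1 atm), 10% Pd/C, EtOAc/MeOH, rt
Reagents that add atoms: none
Why: Hydrogenolysis of the two aryl benzyl ethers over palladium should be much faster than cleavage of the cyclic benzylic C2–O1 bond or reduction of the electron-rich aryl ketone, provided the reaction is stopped once 23 is consumed.

**Compound list**

1 | (S)-5-(hydroxymethyl)furan-2(5H)-one | O=C1C=C[C@@H](CO)O1 | starting material
2 | (S)-5-[(trityloxy)methyl]furan-2(5H)-one | O=C1C=C[C@@H](COC(c2ccccc2)(c2ccccc2)c2ccccc2)O1 | intermediate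
3 | syringaldehyde (4-hydroxy-3,5-dimethoxybenzaldehyde) | COc1cc(C=O)cc(OC)c1O | starting material
4 | 4-(benzyloxy)-3,5-dimethoxybenzaldehyde | O=Cc1cc(OC)c(OCc2ccccc2)c(OC)c1 | intermediate
5 | (chloromethyl)(isopropoxy)dimethylsilane | CC(C)O[Si](C)(C)CCl | starting material
6 | [(isopropoxydimethylsilyl)methyl]magnesium chloride | CC(C)O[Si](C)(C)C[Mg]Cl | intermediate
7 | chloromagnesium (4S,5S)-4-[(isopropoxydimethylsilyl)methyl]-5-[(trityloxy)methyl]-4,5-dihydrofuran-2-olate (enolate) | Cl[Mg]OC1=C[C@H](C[Si](C)(C)OC(C)C)[C@@H](COC(c2ccccc2)(c2ccccc2)c2ccccc2)O1 | intermediate (not isolated)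
8 | chloromagnesium alkoxide of 9 (aldolate, carbinol epimers) | Cl[Mg]OC(c1cc(OC)c(OCc2ccccc2)c(OC)c1)[C@@H]1C(=O)O[C@H](COC(c2ccccc2)(c2ccccc2)c2ccccc2)[C@H]1C[Si](C)(C)OC(C)C | intermediate (not isolated)
9 | (3R,4S,5S)-3-{[4-(benzyloxy)-3,5-dimethoxyphenyl](hydroxy)methyl}-4-{[dimethyl(propan-2-yloxy)silyl]methyl}-5-[(trityloxy)methyl]oxolan-2-one (carbinol epimers) | OC(c1cc(OC)c(OCc2ccccc2)c(OC)c1)[C@@H]1C(=O)O[C@H](COC(c2ccccc2)(c2ccccc2)c2ccccc2)[C@H]1C[Si](C)(C)OC(C)C | intermediate
10 | (3R,4R,5S)-3-{[4-(benzyloxy)-3,5-dimethoxyphenyl](hydroxy)methyl}-4-(hydroxymethyl)-5-[(trityloxy)methyl]oxolan-2-one (carbinol epimers) | OC(c1cc(OC)c(OCc2ccccc2)c(OC)c1)[C@@H]1C(=O)O[C@H](COC(c2ccccc2)(c2ccccc2)c2ccccc2)[C@H]1CO | intermediate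
11 | (3R,4R,5S)-3-{[4-(benzyloxy)-3,5-dimethoxyphenyl](hydroxy)methyl}-4-{[(tert-butyldiphenylsilyl)oxy]methyl}-5-[(trityloxy)methyl]oxolan-2-one (carbinol epimers) | OC(c1cc(OC)c(OCc2ccccc2)c(OC)c1)[C@@H]1C(=O)O[C@H](COC(c2ccccc2)(c2ccccc2)c2ccccc2)[C@H]1CO[Si](c1ccccc1)(c1ccccc1)C(C)(C)C | intermediate
12 | (2S,3R,4S)-1-[4-(benzyloxy)-3,5-dimethoxyphenyl]-3-{[(tert-butyldiphenylsilyl)oxy]methyl}-2-(hydroxymethyl)-5-(trityloxy)pentane-1,4-diol (C1 epimers) | OC(c1cc(OC)c(OCc2ccccc2)c(OC)c1)[C@H](CO)[C@H](CO[Si](c1ccccc1)(c1ccccc1)C(C)(C)C)[C@H](O)COC(c1ccccc1)(c1ccccc1)c1ccccc1 | intermediate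
13 | (2S,3R,4S)-2-{[4-(benzyloxy)-3,5-dimethoxyphenyl](hydroxy)methyl}-3-{[(tert-butyldiphenylsilyl)oxy]methyl}-4-hydroxy-5-(trityloxy)pentyl 4-methylbenzenesulfonate (primary tosylate of 12) | OC(c1cc(OC)c(OCc2ccccc2)c(OC)c1)[C@H](COS(=O)(=O)c1ccc(C)cc1)[C@H](CO[Si](c1ccccc1)(c1ccccc1)C(C)(C)C)[C@H](O)COC(c1ccccc1)(c1ccccc1)c1ccccc1 | intermediate (not isolated)
14 | [4-(benzyloxy)-3,5-dimethoxyphenyl]{(3S,4R,5S)-4-{[(tert-butyldiphenylsilyl)oxy]methyl}-5-[(trityloxy)methyl]oxolan-3-yl}methanol (carbinol epimers) | OC(c1cc(OC)c(OCc2ccccc2)c(OC)c1)[C@@H]1CO[C@H](COC(c2ccccc2)(c2ccccc2)c2ccccc2)[C@H]1CO[Si](c1ccccc1)(c1ccccc1)C(C)(C)C | intermediate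
15 | [4-(benzyloxy)-3,5-dimethoxyphenyl]{(3S,4R,5S)-4-{[(tert-butyldiphenylsilyl)oxy]methyl}-5-[(trityloxy)methyl]oxolan-3-yl}methanone | O=C(c1cc(OC)c(OCc2ccccc2)c(OC)c1)[C@@H]1CO[C@H](COC(c2ccccc2)(c2ccccc2)c2ccccc2)[C@H]1CO[Si](c1ccccc1)(c1ccccc1)C(C)(C)C | intermediate
16 | [4-(benzyloxy)-3,5-dimethoxyphenyl]{(3S,4R,5S)-4-{[(tert-butyldiphenylsilyl)oxy]methyl}-5-(hydroxymethyl)oxolan-3-yl}methanone | O=C(c1cc(OC)c(OCc2ccccc2)c(OC)c1)[C@@H]1CO[C@H](CO)[C@H]1CO[Si](c1ccccc1)(c1ccccc1)C(C)(C)C | intermediate
17 | (2S,3R,4S)-4-[4-(benzyloxy)-3,5-dimethoxybenzoyl]-3-{[(tert-butyldiphenylsilyl)oxy]methyl}oxolane-2-carbaldehyde | O=C(c1cc(OC)c(OCc2ccccc2)c(OC)c1)[C@@H]1CO[C@H](C=O)[C@H]1CO[Si](c1ccccc1)(c1ccccc1)C(C)(C)C | intermediate (not isolated)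
18 | (2S,3R,4S)-4-[4-(benzyloxy)-3,5-dimethoxybenzoyl]-3-{[(tert-butyldiphenylsilyl)oxy]methyl}oxolane-2-carboxylic acid | O=C(c1cc(OC)c(OCc2ccccc2)c(OC)c1)[C@@H]1CO[C@H](C(=O)O)[C@H]1CO[Si](c1ccccc1)(c1ccccc1)C(C)(C)C | intermediate
19 | 4-bromo-2,6-dimethoxyphenol | COc1cc(Br)cc(OC)c1O | starting material
20 | 2-(benzyloxy)-5-bromo-1,3-dimethoxybenzene | COc1cc(Br)cc(OC)c1OCc1ccccc1 | intermediate
21 | cesium (2S,3R,4S)-4-[4-(benzyloxy)-3,5-dimethoxybenzoyl]-3-{[(tert-butyldiphenylsilyl)oxy]methyl}oxolane-2-carboxylate | O=C(c1cc(OC)c(OCc2ccccc2)c(OC)c1)[C@@H]1CO[C@H](C(=O)[O-])[C@H]1CO[Si](c1ccccc1)(c1ccccc1)C(C)(C)C.[Cs+] | intermediate (not isolated)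
22 | [4-(benzyloxy)-3,5-dimethoxyphenyl]{(3S,4R,5S)-5-[4-(benzyloxy)-3,5-dimethoxyphenyl]-4-{[(tert-butyldiphenylsilyl)oxy]methyl}oxolan-3-yl}methanone | O=C(c1cc(OC)c(OCc2ccccc2)c(OC)c1)[C@@H]1CO[C@H](c2cc(OC)c(OCc3ccccc3)c(OC)c2)[C@H]1CO[Si](c1ccccc1)(c1ccccc1)C(C)(C)C | intermediate
23 | [4-(benzyloxy)-3,5-dimethoxyphenyl]{(3S,4R,5S)-5-[4-(benzyloxy)-3,5-dimethoxyphenyl]-4-(hydroxymethyl)oxolan-3-yl}methanone | O=C(c1cc(OC)c(OCc2ccccc2)c(OC)c1)[C@@H]1CO[C@H](c2cc(OC)c(OCc3ccccc3)c(OC)c2)[C@H]1CO | intermediate
24 | (4-hydroxy-3,5-dimethoxyphenyl)[(3S,4R,5S)-5-(4-hydroxy-3,5-dimethoxyphenyl)-4-(hydroxymethyl)oxolan-3-yl]methanone | COc1cc(C(=O)[C@@H]2CO[C@H](c3cc(OC)c(O)c(OC)c3)[C@H]2CO)cc(OC)c1O | target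

**Step count and risk**

Total steps: 15. Longest linear sequence: 12 steps (steps 1, 4–11 and 13–15, from compound 1).

Steps most likely to fail:

1. Step 4 (three-component coupling). What may go wrong: incomplete 1,4-addition to the lactone, consumption of the aldehyde by unreacted Grignard reagent, or reversal of the aldol before the quench. Fallback: the two bond formations are separated. Setting out from 2 and 6, the copper-catalysed addition is quenched at the enolate stage (7, aq. NH4Cl) and the saturated lactone (4S,5S)-4-{[dimethyl(propan-2-yloxy)silyl]methyl}-5-[(trityloxy)methyl]oxolan-2-one F1 is isolated. It is deprotonated with LiN(iPr)2 in THF at −78 °C to the lithium enolate F2, which is treated with 4 to give the lithium aldolate F3, again with approach trans to the C4 substituent. Aqueous NH4Cl then returns the route to 9.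

2. Step 13 (decarboxylative arylation). What may go wrong: slow oxidative addition of the electron-rich aryl bromide to nickel, loss of the C2 radical by hydrogen abstraction, or insufficient facial discrimination at C2. Fallback: the acid is activated as a redox-active ester and coupled with an aryl nucleophile instead of an aryl electrophile. Setting out from 18, N-hydroxyphthalimide and N,N'-diisopropylcarbodiimide (DMAP cat., CH2Cl2) give the N-hydroxyphthalimide ester F4. Bromide 20 is converted with n-BuLi (THF, −78 °C) into the aryllithium F5 and then with ZnCl2 into the arylzinc chloride F6. Nickel-catalysed decarboxylative Negishi-type coupling of F4 with F6 (NiCl2·glyme, 4,4'-di-tert-butyl-2,2'-bipyridine, THF/DMF, rt) proceeds through the same C2 radical, is tolerant of the ketone, and returns the route to 22.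

3. Step 8 (ring closure). What may go wrong: loss of regioselectivity in the sulfonylation (attack at a secondary hydroxyl) or sluggish displacement of the tosylate. Fallback: the ring is closed without a sulfonate by intramolecular Mitsunobu etherification. Setting out from 12, PPh3 and diisopropyl azodicarboxylate (THF, 0 °C to rt) activate the least hindered, primary hydroxyl as its oxyphosphonium ion, and the secondary hydroxyl closes the five-membered ring with retention at its own carbon, returning the route directly to 14. Further compounds made: none F0.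

**Further compounds**

F1 | step 4 | (4S,5S)-4-{[dimethyl(propan-2-yloxy)silyl]methyl}-5-[(trityloxy)methyl]oxolan-2-one | O=C1C[C@H](C[Si](C)(C)OC(C)C)[C@@H](COC(c2ccccc2)(c2ccccc2)c2ccccc2)O1
F2 | step 4 | lithium enolate of F1 | [Li]OC1=C[C@H](C[Si](C)(C)OC(C)C)[C@@H](COC(c2ccccc2)(c2ccccc2)c2ccccc2)O1
F3 | step 4 | lithium alkoxide of 9 (lithium aldolate) | [Li]OC(c1cc(OC)c(OCc2ccccc2)c(OC)c1)[C@@H]1C(=O)O[C@H](COC(c2ccccc2)(c2ccccc2)c2ccccc2)[C@H]1C[Si](C)(C)OC(C)C
F4 | step 13 | 1,3-dioxoisoindolin-2-yl (2S,3R,4S)-4-[4-(benzyloxy)-3,5-dimethoxybenzoyl]-3-{[(tert-butyldiphenylsilyl)oxy]methyl}oxolane-2-carboxylate | O=C(c1cc(OC)c(OCc2ccccc2)c(OC)c1)[C@@H]1CO[C@H](C(=O)ON2C(=O)c3ccccc3C2=O)[C@H]1CO[Si](c1ccccc1)(c1ccccc1)C(C)(C)C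
F5 | step 13 | [4-(benzyloxy)-3,5-dimethoxyphenyl]lithium | [Li]c1cc(OC)c(OCc2ccccc2)c(OC)c1
F6 | step 13 | [4-(benzyloxy)-3,5-dimethoxyphenyl]zinc chloride | Cl[Zn]c1cc(OC)c(OCc2ccccc2)c(OC)c1
F0 | step 8 | none | none
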